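The bicyclo[3.3.1]nonane is disconnected at C1–C8. Its quaternary bridgehead C5 sits between two oxygenated carbons, the enol carbon C4 of ring A and the bridging carbonyl C9; in a cyclohexa-2,5-diene in which both are methyl enol ether carbons they are enantiotopic and C5 is prochiral. A chiral copper carbenoid generated at C8 cyclopropanates one of these enol ethers, closing a cyclopentanone and a cyclopropane in one operation and fixing C5 and C1 together with two temporary centres; opening the donor–acceptor cyclopropane at C8–C9 then releases ring B. The precursor is the achiral diazoketone that carries geranyl and a CH2COCHN2 arm on the carbon between the two enol ethers.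

Key step: step 6

Remark: bicyclic compounds are named with the locants of the target core (C1 bridgehead next to C8, C2–C3–C4 in ring A, C5 geranyl bridgehead, C6–C7–C8 in ring B, C9 bridge); geranyl = (2E)-3,7-dimethylocta-2,6-dien-1-yl, prenyl = 3-methylbut-2-en-1-yl.
Remark: the enolised 2,4-dione of the target is a freely equilibrating tautomeric pair and is delivered as such.
Remark: both antipodes of the bis(oxazoline) ligand are available; the one that delivers 12 as drawn is used.

Step 1
Reactants: 1 1,3-dimethoxybenzene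
Product: 2 1,5-dimethoxycyclohexa-1,4-diene
Conditions: Li, liq. NH3, t-BuOH, THF, −78 to −33 °C
Reagents that add atoms: none
Why: Birch reduction of a resorcinol diether places both donor-substituted carbons on the double bonds of the unconjugated 1,4-diene, so the two enol ethers flank one CH2 group.

Step 2
Reactants: 2 1,5-dimethoxycyclohexa-1,4-diene; 3 geranyl bromide
Product: 5 6-geranyl-1,5-dimethoxycyclohexa-1,4-diene, via lithiated diene 4 (not isolated)
Conditions: t-BuLi, THF, −78 °C; then 3, −78 to −20 °C
Reagents that add atoms: none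
Why: The CH2 between the two methoxy-bearing carbons is doubly allylic and its lithium is held by both oxygens, so t-BuLi metalates there and the cyclohexadienyl anion is alkylated at its central carbon by the primary allylic bromide (SN2 alkylation of a Birch-type dienyl anion).

Step 3
Reactants: 5 6-geranyl-1,5-dimethoxycyclohexa-1,4-diene; 6 tert-butyl bromoacetate
Product: 8 tert-butyl 2-(1-geranyl-2,6-dimethoxycyclohexa-2,5-dien-1-yl)acetate, via lithiated geranyl diene 7 (not isolated)
Conditions: t-BuLi, THF, −78 °C; then 6, −78 °C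
Reagents that add atoms: none
Why: A second metalation at the same, now tertiary, carbon and SN2 alkylation with the α-bromo ester build the quaternary centre; geranyl goes in first because an ester already in place would be enolised instead, and the tert-butyl group keeps the carbanion away from the ester carbonyl.

Step 4
Reactants: 8 tert-butyl 2-(1-geranyl-2,6-dimethoxycyclohexa-2,5-dien-1-yl)acetate
Product: 9 potassium 2-(1-geranyl-2,6-dimethoxycyclohexa-2,5-dien-1-yl)acetate
Conditions: KOH, MeOH/H2O, reflux; evaporate and dry, salt isolated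
Reagents that add atoms: potassium hydroxide, [K+].[OH-]
Why: Saponification is used because the usual acidic cleavage of a tert-butyl ester would hydrolyse both enol ethers, and the product is kept as its salt so that no free carboxylic acid can add to an enol ether.

Step 5
Reactants: 9 potassium 2-(1-geranyl-2,6-dimethoxycyclohexa-2,5-dien-1-yl)acetate
Product: 11 1-diazo-3-(1-geranyl-2,6-dimethoxycyclohexa-2,5-dien-1-yl)propan-2-one (achiral), via mixed carbonic anhydride 10 (not isolated)
Conditions: i-BuOCOCl, N-methylmorpholine (cat.), THF, −15 °C; then CH2N2, Et2O, 0 °C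
Reagents that add atoms: diazomethane, C=[N+]=[N-]
Why: Acylation of diazomethane by a mixed carbonic anhydride (first stage of an Arndt–Eistert sequence) gives the diazoketone under neutral conditions, the departing monoalkyl carbonate acting as the base, so that no hydrogen chloride is formed.

Step 6
Reactants: 11 1-diazo-3-(1-geranyl-2,6-dimethoxycyclohexa-2,5-dien-1-yl)propan-2-one
Product: 12 (1R,2S,6S,9R)-6-geranyl-1,5-dimethoxytricyclo[4.3.0.0^2,9]non-4-en-8-one (core atoms: C9–OMe, C1–H, C5–geranyl, C8–H; C7 ketone; C3=C4 enol ether)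
Conditions: [Cu(MeCN)4]PF6 (5 mol %), (S,S)-tBu-box (6 mol %), toluene, 40 °C, slow addition of 11
Reagents that add atoms: none
Why: The monovalent copper–bis(oxazoline) complex decomposes the diazoketone to an electrophilic copper carbenoid at C8, which adds suprafacially in a concerted, asynchronous [2+1] manner to one enol ether double bond and forms C8–C1 and C8–C9. The closest known reaction type is the copper–bis(oxazoline)-catalysed enantioselective intramolecular cyclopropanation of α-diazo ketones and α-diazo-β-keto sulfones tethered to 2,6-dimethoxycyclohexa-2,5-dienes. The cyclopentanone (C5–C6–C7–C8–C9) closes in the exo mode, C1 of the attacked alkene staying outside the five-membered ring, and the cyclopropane (C1–C8–C9) closes as the three-membered ring of the same cycloaddition, so the fusion is necessarily cis. C5 becomes stereogenic through the choice between the enantiotopic C9=C1 and C4=C3 enol ethers, which the chiral ligand controls, whereas C9, C1 and C8 follow from C5 because the two-atom tether reaches only the ring face that carries it and the addition is suprafacial. The step needs enantiotopic-group selectivity and chemoselectivity over the two geranyl alkenes and over C–H insertion; the enol ethers are the most electron-rich alkenes, two of them are held rigidly beside the carbenoid, and they lead to a five-membered ketone whereas the nearest geranyl alkene would have to close a six-membered one.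

Step 7
Reactants: 12 tricyclic cyclopropyl ketone
Product: 14 5-geranyl-4,9,9-trimethoxybicyclo[3.3.1]non-3-en-7-one (C1–H bridgehead; C1 and C5 as in 12), via silyl enol ether 13 (not isolated)
Conditions: Me3SiOTf (0.1 equiv), MeOSiMe3, 2,6-lutidine (cat.), CH2Cl2, −78 to −40 °C; then K2CO3 (cat.), MeOH, 0 °C
Reagents that add atoms: methoxytrimethylsilane, CO[Si](C)(C)C
Why: Silyl triflate activates the ketone of the donor–acceptor cyclopropane, the methoxy group on C9 pushes open C8–C9 (C8–C1 has no donor) and the oxocarbenium ion is captured by the silyl ether as a dimethyl ketal (acid-promoted alcoholysis of an alkoxycyclopropyl ketone to a γ-keto ketal, run aprotically so that the second enol ether and the alkenes are untouched), which leaves C7 as the only carbonyl group for steps 8 to 10; methanolysis of the silyl enol ether frees the ketone and no stereocentre is created.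

Step 8
Reactants: 14 5-geranyl-4,9,9-trimethoxybicyclo[3.3.1]non-3-en-7-one
Product: 16 5-geranyl-4,9,9-trimethoxy-8,8-dimethylbicyclo[3.3.1]non-3-en-7-one, via 8-monomethyl ketone 15 (not isolated)
Conditions: KOt-Bu, MeI, THF/t-BuOH, 0 °C to rt
Reagents that add atoms: iodomethane, CI
Why: Double enolate methylation under equilibrating conditions should go to C8 because the other α-carbon, C6, is neopentyl (next to the quaternary C5) and is alkylated much more slowly, and the second methyl group enters through the more substituted C7=C8 enolate, as in the gem-dimethylation of 3,3-disubstituted cyclohexanones at the distal α-carbon.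

Step 9
Reactants: 16 5-geranyl-4,9,9-trimethoxy-8,8-dimethylbicyclo[3.3.1]non-3-en-7-one
Product: 17 5-geranyl-4,9,9-trimethoxy-8,8-dimethyl-7-methylidenebicyclo[3.3.1]non-3-ene
Conditions: Ph3PCH3Br, KOt-Bu, toluene, 90 °C
Reagents that add atoms: methyltriphenylphosphonium bromide, [Br-].C[P+](c1ccccc1)(c1ccccc1)c1ccccc1
Why: Wittig methylenation under the forcing conditions used for hindered ketones is chemoselective here because C7 is the only carbonyl group while the more accessible C9 carbonyl is still a ketal.

Step 10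
Reactants: 17 7-methylidene compound; 18 1-bromo-2-methylprop-1-ene
Product: 20 5-geranyl-4,9,9-trimethoxy-8,8-dimethyl-7-endo-prenylbicyclo[3.3.1]non-3-ene (C7–H exo, as in the target), via B-alkyl-9-BBN 19 (not isolated)
Conditions: 9-BBN, THF, 50 °C; then 18, Pd(dppf)Cl2 (5 mol %), 3 M aq NaOH, THF, 60 °C
Reagents that add atoms: none
Why: 9-BBN adds to the only 1,1-disubstituted alkene (trisubstituted alkenes and the hindered enol ether react far more slowly, and the ketal protects C9 from reduction) with boron on the terminal carbon, and it should approach the exo face of ring B because ring A closes off the concave endo face of C7 in the chair conformer, so hydrogen enters C7 exo and the CH2B arm is endo; the B-alkyl Suzuki–Miyaura coupling then completes the prenyl group without touching C7.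

Step 11
Reactants: 20 7-endo-prenyl enol ether ketal
Product: 21 5-geranyl-4,9,9-trimethoxy-8,8-dimethyl-7-endo-prenylbicyclo[3.3.1]non-3-en-2-one
Conditions: t-BuOOH (decane), PhI(OAc)2, Cs2CO3 (cat.), EtOAc, −20 °C
Reagents that add atoms: tert-butyl hydroperoxide, CC(C)(C)OO
Why: Peroxyl-radical allylic oxidation (hydroperoxide with a hypervalent iodine oxidant) should convert the C2 methylene into a ketone because its C–H bonds are allylic to the enol ether and give a radical stabilised by the C4 methoxy group, which makes them weaker and more electron-rich than the allylic C–H bonds of the prenyl and geranyl chains; this is the way bicyclic methyl enol ethers of this family are turned into vinylogous esters.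

Step 12
Reactants: 21 vinylogous ester ketal
Product: 22 5-geranyl-4-methoxy-8,8-dimethyl-7-endo-prenylbicyclo[3.3.1]non-3-ene-2,9-dione
Conditions: PPTS (cat.), acetone/H2O (9:1), 45 °C
Reagents that add atoms: water, O
Why: Mild acid hydrolysis of the dimethyl ketal, helped by relief of the 1,3-diaxial strain between a ketal oxygen and the axial C8 methyl, frees the C9 ketone, while the vinylogous ester (far less acid-labile than the enol ether it replaced) and the trisubstituted alkenes survive.

Step 13
Reactants: 22 5-geranyl-4-methoxy-8,8-dimethyl-7-endo-prenylbicyclo[3.3.1]non-3-ene-2,9-dione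
Product: 23 3-trimethylsilyl derivative of 22
Conditions: lithium 2,2,6,6-tetramethylpiperidide (LiTMP), Me3SiCl, THF, −78 °C
Reagents that add atoms: chlorotrimethylsilane, C[Si](C)(C)Cl
Why: In situ silylation of the kinetically formed C3 vinyl anion (α to the C2 carbonyl and held by the C4 methoxy group) blocks C3, the established device for steering the next lithiation to a bridgehead that is hindered by a neighbouring quaternary carbon.

Step 14
Reactants: 23 3-trimethylsilyl vinylogous ester; 24 prenyl bromide
Product: 26 5-geranyl-4-methoxy-8,8-dimethyl-1,7-diprenyl-3-trimethylsilylbicyclo[3.3.1]non-3-ene-2,9-dione, via C1-lithio species 25 (not isolated)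
Conditions: LiN(i-Pr)2 (LDA), THF, −78 °C; then 24, −78 to −30 °C
Reagents that add atoms: none
Why: With C3 blocked, LDA removes the bridgehead hydrogen at C1, which is flanked by the C2 and C9 carbonyl groups, and the pyramidal bridgehead carbanion is alkylated at the primary carbon of the allylic bromide (bridgehead lithiation–alkylation of bicyclo[3.3.1]nonane-2,4,9-trione enol ethers), the configuration at C1 being fixed by the bicycle.

Step 15
Reactants: 26 1-prenyl-3-trimethylsilyl compound
Product: 27 5-geranyl-4-methoxy-8,8-dimethyl-1,7-diprenylbicyclo[3.3.1]non-3-ene-2,9-dione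
Conditions: Bu4NF, wet THF, 0 °C
Reagents that add atoms: none
Why: Fluoride-induced protodesilylation removes the blocking group because the C3–Si bond is activated by the adjacent carbonyl group, and nothing else in the molecule is fluoride-labile.

Step 16
Reactants: 28 3,4-dihydroxybenzoic acid
Product: 29 tert-butyldimethylsilyl 3,4-bis(tert-butyldimethylsilyloxy)benzoate
Conditions: t-BuMe2SiCl, imidazole, DMF, rt
Reagents that add atoms: tert-butylchlorodimethylsilane, CC(C)(C)[Si](C)(C)Cl
Why: Exhaustive silylation protects the catechol as ethers that withstand the lithium amide chemistry yet fall to hydroxide at the end, and turns the acid into a silyl ester that can be converted into the chloride without acid.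

Step 17
Reactants: 29 tris-silylated 3,4-dihydroxybenzoic acid
Product: 30 3,4-bis(tert-butyldimethylsilyloxy)benzoyl chloride
Conditions: (COCl)2, DMF (cat.), CH2Cl2, 0 °C to rt
Reagents that add atoms: oxalyl chloride, ClC(=O)C(=O)Cl
Why: Vilsmeier-type activation converts a silyl ester directly into the acid chloride under neutral conditions that leave the aryl silyl ethers intact.

Step 18
Reactants: 27 5-geranyl-4-methoxy-8,8-dimethyl-1,7-diprenylbicyclo[3.3.1]non-3-ene-2,9-dione; 30 3,4-bis(tert-butyldimethylsilyloxy)benzoyl chloride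
Product: 32 3-[3,4-bis(tert-butyldimethylsilyloxy)benzoyl]-5-geranyl-4-methoxy-8,8-dimethyl-1,7-diprenylbicyclo[3.3.1]non-3-ene-2,9-dione, via C3-lithio species 31 (not isolated)
Conditions: LiTMP, THF, −78 °C; then 30, −78 to −40 °C
Reagents that add atoms: none
Why: LiTMP removes the only remaining acidic hydrogen, the vinylic C3–H between the C2 carbonyl and the C4 methoxy group, and the vinyllithium is acylated by the acid chloride (C3 lithiation–acylation of the trione methyl enol ether), the hindered amide being unable to add to the carbonyl groups.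

Step 19
Reactants: 32 silyl-protected methyl enol ether of the target
Product: 33 CNP0160101.2, (1S,5S,7S)-3-(3,4-dihydroxybenzoyl)-5-geranyl-4-hydroxy-8,8-dimethyl-1,7-diprenylbicyclo[3.3.1]non-3-ene-2,9-dione
Conditions: LiOH·H2O, degassed dioxane/H2O, 90 °C; then 1 M HCl to pH 3, 0 °C
Reagents that add atoms: lithium hydroxide, [Li+].[OH-]
Why: Hydroxide cleaves the vinylogous methyl ester by conjugate addition–elimination at C4 and the aryl silyl ethers by attack at silicon, and the resulting triketone enolate and phenolates resist further attack until acidification releases the target, none of the three stereocentres being epimerisable.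

Compound list
1 | 1,3-dimethoxybenzene | COc1cccc(OC)c1 | starting material
2 | 1,5-dimethoxycyclohexa-1,4-diene | COC1=CCC=C(OC)C1 | intermediate
3 | geranyl bromide, (2E)-1-bromo-3,7-dimethylocta-2,6-diene | CC(C)=CCC/C(C)=C/CBr | starting material
4 | 6-lithio-1,5-dimethoxycyclohexa-1,4-diene | [Li]C1C(OC)=CCC=C1OC | intermediate
5 | 6-geranyl-1,5-dimethoxycyclohexa-1,4-diene | CC(C)=CCC/C(C)=C/CC1C(OC)=CCC=C1OC | intermediate
6 | tert-butyl bromoacetate | CC(C)(C)OC(=O)CBr | starting material
7 | 6-geranyl-6-lithio-1,5-dimethoxycyclohexa-1,4-diene | CC(C)=CCC/C(C)=C/CC1([Li])C(OC)=CCC=C1OC | intermediate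
8 | tert-butyl 2-(1-geranyl-2,6-dimethoxycyclohexa-2,5-dien-1-yl)acetate | CC(C)=CCC/C(C)=C/CC1(CC(=O)OC(C)(C)C)C(OC)=CCC=C1OC | intermediate
9 | potassium 2-(1-geranyl-2,6-dimethoxycyclohexa-2,5-dien-1-yl)acetate | CC(C)=CCC/C(C)=C/CC1(CC(=O)[O-])C(OC)=CCC=C1OC.[K+] | intermediate
10 | isobutyl carbonic 2-(1-geranyl-2,6-dimethoxycyclohexa-2,5-dien-1-yl)acetic anhydride | CC(C)=CCC/C(C)=C/CC1(CC(=O)OC(=O)OCC(C)C)C(OC)=CCC=C1OC | intermediate
11 | 1-diazo-3-(1-geranyl-2,6-dimethoxycyclohexa-2,5-dien-1-yl)propan-2-one (achiral, prochiral at the ring carbon) | CC(C)=CCC/C(C)=C/CC1(CC(=O)C=[N+]=[N-])C(OC)=CCC=C1OC | intermediate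
12 | (1R,2S,6S,9R)-6-geranyl-1,5-dimethoxytricyclo[4.3.0.0^2,9]non-4-en-8-one | CC(C)=CCC/C(C)=C/C[C@]12CC(=O)[C@@H]3[C@H](CC=C1OC)[C@]23OC | intermediate
13 | 5-geranyl-4,9,9-trimethoxy-7-trimethylsilyloxybicyclo[3.3.1]nona-3,7-diene (C1 and C5 as in 12) | CC(C)=CCC/C(C)=C/C[C@]12CC(O[Si](C)(C)C)=C[C@H](CC=C1OC)C2(OC)OC | intermediate
14 | 5-geranyl-4,9,9-trimethoxybicyclo[3.3.1]non-3-en-7-one (C1–H; C1 and C5 as in 12) | CC(C)=CCC/C(C)=C/C[C@]12CC(=O)C[C@H](CC=C1OC)C2(OC)OC | intermediate
15 | 5-geranyl-4,9,9-trimethoxy-8-methylbicyclo[3.3.1]non-3-en-7-one (C8 epimers) | CC(C)=CCC/C(C)=C/C[C@]12CC(=O)C(C)[C@H](CC=C1OC)C2(OC)OC | intermediate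
16 | 5-geranyl-4,9,9-trimethoxy-8,8-dimethylbicyclo[3.3.1]non-3-en-7-one | CC(C)=CCC/C(C)=C/C[C@]12CC(=O)C(C)(C)[C@H](CC=C1OC)C2(OC)OC | intermediate
17 | 5-geranyl-4,9,9-trimethoxy-8,8-dimethyl-7-methylidenebicyclo[3.3.1]non-3-ene | CC(C)=CCC/C(C)=C/C[C@]12CC(=C)C(C)(C)[C@H](CC=C1OC)C2(OC)OC | intermediate
18 | 1-bromo-2-methylprop-1-ene | CC(C)=CBr | starting material
19 | 9-[(5-geranyl-4,9,9-trimethoxy-8,8-dimethylbicyclo[3.3.1]non-3-en-7-yl)methyl]-9-borabicyclo[3.3.1]nonane (C7–H exo, CH2B endo) | CC(C)=CCC/C(C)=C/C[C@]12C[C@H](CB3C4CCCC3CCC4)C(C)(C)[C@H](CC=C1OC)C2(OC)OC | intermediate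
20 | 5-geranyl-4,9,9-trimethoxy-8,8-dimethyl-7-endo-prenylbicyclo[3.3.1]non-3-ene (C7–H exo) | CC(C)=CCC/C(C)=C/C[C@]12C[C@H](CC=C(C)C)C(C)(C)[C@H](CC=C1OC)C2(OC)OC | intermediate
21 | 5-geranyl-4,9,9-trimethoxy-8,8-dimethyl-7-endo-prenylbicyclo[3.3.1]non-3-en-2-one | CC(C)=CCC/C(C)=C/C[C@]12C[C@H](CC=C(C)C)C(C)(C)[C@H](C(=O)C=C1OC)C2(OC)OC | intermediate
22 | 5-geranyl-4-methoxy-8,8-dimethyl-7-endo-prenylbicyclo[3.3.1]non-3-ene-2,9-dione | CC(C)=CCC/C(C)=C/C[C@]12C[C@H](CC=C(C)C)C(C)(C)[C@H](C(=O)C=C1OC)C2=O | intermediate
23 | 5-geranyl-4-methoxy-8,8-dimethyl-7-endo-prenyl-3-trimethylsilylbicyclo[3.3.1]non-3-ene-2,9-dione | CC(C)=CCC/C(C)=C/C[C@]12C[C@H](CC=C(C)C)C(C)(C)[C@H](C(=O)C([Si](C)(C)C)=C1OC)C2=O | intermediate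
24 | prenyl bromide, 1-bromo-3-methylbut-2-ene | CC(C)=CCBr | starting material
25 | 1-lithio derivative of 23 | CC(C)=CCC/C(C)=C/C[C@]12C[C@H](CC=C(C)C)C(C)(C)[C@]([Li])(C(=O)C([Si](C)(C)C)=C1OC)C2=O | intermediate
26 | 5-geranyl-4-methoxy-8,8-dimethyl-1,7-diprenyl-3-trimethylsilylbicyclo[3.3.1]non-3-ene-2,9-dione | CC(C)=CCC/C(C)=C/C[C@]12C[C@H](CC=C(C)C)C(C)(C)[C@](CC=C(C)C)(C(=O)C([Si](C)(C)C)=C1OC)C2=O | intermediate
27 | 5-geranyl-4-methoxy-8,8-dimethyl-1,7-diprenylbicyclo[3.3.1]non-3-ene-2,9-dione | CC(C)=CCC/C(C)=C/C[C@]12C[C@H](CC=C(C)C)C(C)(C)[C@](CC=C(C)C)(C(=O)C=C1OC)C2=O | intermediate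
28 | 3,4-dihydroxybenzoic acid | OC(=O)c1ccc(O)c(O)c1 | starting material
29 | tert-butyldimethylsilyl 3,4-bis(tert-butyldimethylsilyloxy)benzoate | CC(C)(C)[Si](C)(C)OC(=O)c1ccc(O[Si](C)(C)C(C)(C)C)c(O[Si](C)(C)C(C)(C)C)c1 | intermediate
30 | 3,4-bis(tert-butyldimethylsilyloxy)benzoyl chloride | ClC(=O)c1ccc(O[Si](C)(C)C(C)(C)C)c(O[Si](C)(C)C(C)(C)C)c1 | intermediate
31 | 3-lithio derivative of 27 | CC(C)=CCC/C(C)=C/C[C@]12C[C@H](CC=C(C)C)C(C)(C)[C@](CC=C(C)C)(C(=O)C([Li])=C1OC)C2=O | intermediate
32 | 3-[3,4-bis(tert-butyldimethylsilyloxy)benzoyl]-5-geranyl-4-methoxy-8,8-dimethyl-1,7-diprenylbicyclo[3.3.1]non-3-ene-2,9-dione | CC(C)=CCC/C(C)=C/C[C@]12C[C@H](CC=C(C)C)C(C)(C)[C@](CC=C(C)C)(C(=O)C(C(=O)c3ccc(O[Si](C)(C)C(C)(C)C)c(O[Si](C)(C)C(C)(C)C)c3)=C1OC)C2=O | intermediate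
33 | CNP0160101.2, (1S,5S,7S)-3-(3,4-dihydroxybenzoyl)-5-geranyl-4-hydroxy-8,8-dimethyl-1,7-diprenylbicyclo[3.3.1]non-3-ene-2,9-dione | CC(C)=CCC/C(C)=C/C[C@]12C[C@H](CC=C(C)C)C(C)(C)[C@](CC=C(C)C)(C(=O)C(C(=O)c3ccc(O)c(O)c3)=C1O)C2=O | target

Total step count: 19 (17 in the main line, 2 for acid chloride 30).
Longest linear sequence: 17 steps (steps 1 to 15, 18 and 19).

Steps most likely to fail

Step 6. The copper carbenoid may discriminate too weakly between the two enantiotopic enol ethers, or be diverted to the nearer geranyl double bond or to C–H insertion. The fallback sets out from carboxylate 9 and rejoins the route at ketone 14. Salt 9 is activated as in step 5 (mixed anhydride 10) and acylates lithiated methyl phenyl sulfone (MeSO2Ph, n-BuLi, THF, −78 °C) to give β-keto sulfone F1. Diazo transfer (p-acetamidobenzenesulfonyl azide, Et3N, MeCN) gives α-diazo-β-keto sulfone F2, a bulkier, doubly stabilised carbenoid precursor of the class for which this copper–bis(oxazoline) desymmetrisation is best established. Cyclopropanation with whichever enantiomer of tBu-box delivers the drawn configuration from F2, otherwise under the conditions of step 6, should give sulfonyl tricycle F3, opening as in step 7 gives silyl enol ether F4 and, after methanolysis, β-keto sulfone F5, and reductive desulfonylation with Al(Hg) in THF/H2O returns 14.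

Step 11. Hydrogen abstraction from the allylic positions of the prenyl and geranyl chains may compete with abstraction at C2. The fallback sets out from 20 and rejoins at 22, replacing the radical C–H oxidation by polar steps that leave isolated trisubstituted alkenes alone. Dilute acid (1 M HCl, THF) hydrolyses enol ether and ketal to 4,9-diketone F6. The C4 ketone can enolise only towards C3, so LDA followed by N-tert-butylbenzenesulfinimidoyl chloride gives the C2=C3 enone F7. Alkaline hydrogen peroxide (H2O2, NaOH, MeOH, 0 °C) epoxidises only this electron-poor alkene to epoxy ketone F8. Pd(PPh3)4 with dppe (zerovalent palladium, toluene, 80 °C) isomerises the epoxy ketone to 2,4-dione F9. O-Methylation with trimethylsilyldiazomethane in MeOH/toluene gives 22 together with its 2-methoxy-4-oxo isomer, which is separated and recycled to F9 with LiOH.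

Step 14. Alkylation of the bridgehead anion next to the C8 gem-dimethyl group may be too slow, so that proton return or decomposition wins. The fallback sets out from 23 and rejoins at 26. The anion is trapped with the smallest electrophile (LDA, then I2) to give bridgehead iodide F10. The bridgehead radical generated from it (allyltributylstannane, AIBN, benzene, 80 °C, Keck allylation) is little affected by the neighbouring quaternary carbon and gives 1-allyl compound F11. Cross-metathesis with 2-methylbut-2-ene (second-generation Grubbs catalyst, 40 °C), which should engage only the monosubstituted alkene, converts allyl into prenyl and gives 26.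

Further compounds
F1 | step 6 | 1-(1-geranyl-2,6-dimethoxycyclohexa-2,5-dien-1-yl)-3-(phenylsulfonyl)propan-2-one | CC(C)=CCC/C(C)=C/CC1(CC(=O)CS(=O)(=O)c2ccccc2)C(OC)=CCC=C1OC
F2 | step 6 | 1-diazo-3-(1-geranyl-2,6-dimethoxycyclohexa-2,5-dien-1-yl)-1-(phenylsulfonyl)propan-2-one | CC(C)=CCC/C(C)=C/CC1(CC(=O)C(=[N+]=[N-])S(=O)(=O)c2ccccc2)C(OC)=CCC=C1OC
F3 | step 6 | 9-phenylsulfonyl derivative of tricycle 12 (sulfonyl on core C8) | CC(C)=CCC/C(C)=C/C[C@]12CC(=O)[C@]3(S(=O)(=O)c4ccccc4)[C@H](CC=C1OC)[C@]23OC
F4 | step 6 | 5-geranyl-4,9,9-trimethoxy-8-phenylsulfonyl-7-trimethylsilyloxybicyclo[3.3.1]nona-3,7-diene | CC(C)=CCC/C(C)=C/C[C@]12CC(O[Si](C)(C)C)=C(S(=O)(=O)c3ccccc3)[C@H](CC=C1OC)C2(OC)OC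
F5 | step 6 | 5-geranyl-4,9,9-trimethoxy-8-phenylsulfonylbicyclo[3.3.1]non-3-en-7-one (C8 epimers) | CC(C)=CCC/C(C)=C/C[C@]12CC(=O)C(S(=O)(=O)c3ccccc3)[C@H](CC=C1OC)C2(OC)OC
F6 | step 11 | 5-geranyl-8,8-dimethyl-7-endo-prenylbicyclo[3.3.1]nonane-4,9-dione | CC(C)=CCC/C(C)=C/C[C@]12C[C@H](CC=C(C)C)C(C)(C)[C@H](CCC1=O)C2=O
F7 | step 11 | 5-geranyl-8,8-dimethyl-7-endo-prenylbicyclo[3.3.1]non-2-ene-4,9-dione | CC(C)=CCC/C(C)=C/C[C@]12C[C@H](CC=C(C)C)C(C)(C)[C@H](C=CC1=O)C2=O
F8 | step 11 | 2,3-epoxy-5-geranyl-8,8-dimethyl-7-endo-prenylbicyclo[3.3.1]nonane-4,9-dione (epoxide face not specified) | CC(C)=CCC/C(C)=C/C[C@]12C[C@H](CC=C(C)C)C(C)(C)[C@H](C3OC3C1=O)C2=O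
F9 | step 11 | 5-geranyl-8,8-dimethyl-7-endo-prenylbicyclo[3.3.1]nonane-2,4,9-trione | CC(C)=CCC/C(C)=C/C[C@]12C[C@H](CC=C(C)C)C(C)(C)[C@H](C(=O)CC1=O)C2=O
F10 | step 14 | 5-geranyl-1-iodo-4-methoxy-8,8-dimethyl-7-endo-prenyl-3-trimethylsilylbicyclo[3.3.1]non-3-ene-2,9-dione | CC(C)=CCC/C(C)=C/C[C@]12C[C@H](CC=C(C)C)C(C)(C)[C@](I)(C(=O)C([Si](C)(C)C)=C1OC)C2=O
F11 | step 14 | 1-allyl-5-geranyl-4-methoxy-8,8-dimethyl-7-endo-prenyl-3-trimethylsilylbicyclo[3.3.1]non-3-ene-2,9-dione | CC(C)=CCC/C(C)=C/C[C@]12C[C@H](CC=C(C)C)C(C)(C)[C@](CC=C)(C(=O)C([Si](C)(C)C)=C1OC)C2=O
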